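**Retrosynthetic overview**

1. Lehualide E is cut at the CH2–CH= bond between the methylene on C6 of the 2-pyranone and the trisubstituted alkene. That bond is made in a one-pot, three-component union of 8-phenyloct-1-yne, AlMe3 and 6-(bromomethyl)-3,4-dimethoxy-5-methyl-2-pyranone (Zr-catalysed syn-methylalumination, then Pd-catalysed alkenyl–CH2 coupling).
2. Enabling feature: the alkene carbon remote from the ring carries one methyl group cis to the pyranylmethyl group, which is the pattern produced by syn addition of CH3–Al across a terminal alkyne. The exocyclic CH2 on C6 is allylic to the ring C5=C6 bond and vinylogously tied through C4=C3 to the C2 lactone carbonyl, so its C–Br bond adds readily to zerovalent palladium, and the same conjugation directs radical bromination to the C6 methyl.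
3. The bromide comes from 3,4-dimethoxy-5,6-dimethyl-2-pyranone, built from a triketide ester: Claisen condensation of methyl methoxyacetate with propanoyl chloride, γ-acylation of the β-keto ester dianion with N-methoxy-N-methylacetamide, lactonization, O-methylation.
4. Ring order: the 2-pyranone is the only ring built, closed at O1–C2 by lactonization (step 3). The phenyl ring is bought in (6-bromohexyl)benzene, which gives the alkyne by acetylide alkylation.

Key step: step 7

Remark: 4 is racemic and 7 is a mixture of diastereomers and keto–enol tautomers; these centres disappear in step 3, and 7 and 8 are drawn as one tautomer each.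

**Route**

Step 1
Reactants: 1 methyl 2-methoxyacetate; 2 propanoyl chloride
Product: 4 methyl 2-methoxy-3-oxopentanoate (racemic), via lithium enolate 3 (not isolated)
Conditions: 1 (2.1 equiv), LiN(iPr)2 (2.1 equiv), THF, −78 °C; then 2 (1.0 equiv), −78 → −20 °C; aq. HCl
Reagents that add atoms: none
Why: Crossed Claisen condensation in which the lithium ester enolate 3 is C-acylated by the acid chloride, while the second equivalent of 3 deprotonates the more acidic β-keto ester as it forms and so blocks double acylation.

Step 2
Reactants: 4 methyl 2-methoxy-3-oxopentanoate; 5 N-methoxy-N-methylacetamide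
Product: 7 methyl 2-methoxy-4-methyl-3,5-dioxohexanoate, via dilithium dianion 6 (not isolated)
Conditions: LiN(iPr)2 (2.2 equiv), THF, −78 → 0 °C; then 5 (1.0 equiv), −78 → 0 °C; aq. HCl
Reagents that add atoms: none
Why: γ-Acylation of a β-keto ester dianion, in which the second deprotonation can only occur at C4 and this most nucleophilic carbon attacks the Weinreb amide, which stops at the ketone stage without over-addition.

Step 3
Reactants: 7 methyl 2-methoxy-4-methyl-3,5-dioxohexanoate
Product: 8 4-hydroxy-3-methoxy-5,6-dimethyl-2H-pyran-2-one
Conditions: DBU (1.5 equiv), PhMe, 60 °C; aq. HCl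
Reagents that add atoms: none
Why: Base-mediated lactonization (6-exo-trig acyl substitution by the C5 enol oxygen on the methyl ester with loss of methanol) is the standard closure of 3,5-dioxo esters to 4-hydroxy-2-pyranones and is driven by formation of the conjugated, acidic hydroxypyranone.

Step 4
Reactants: 8 4-hydroxy-3-methoxy-5,6-dimethyl-2H-pyran-2-one
Product: 9 3,4-dimethoxy-5,6-dimethyl-2H-pyran-2-one
Conditions: Me2SO4 (1.5 equiv), K2CO3 (2 equiv), acetone, reflux
Reagents that add atoms: dimethyl sulfate, COS(=O)(=O)OC
Why: Williamson-type O-methylation of the vinylogous acid, where K2CO3/Me2SO4 in acetone is expected to methylate the C4 oxygen of the ambident anion in preference to the C2 carbonyl oxygen, giving the 2-pyranone and not the isomeric 4-pyranone.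

Step 5
Reactants: 9 3,4-dimethoxy-5,6-dimethyl-2H-pyran-2-one
Product: 10 6-(bromomethyl)-3,4-dimethoxy-5-methyl-2H-pyran-2-one
Conditions: NBS (1.05 equiv), AIBN (5 mol %), PhCF3, 80 °C
Reagents that add atoms: N-bromosuccinimide, O=C1CCC(=O)N1Br
Why: Wohl–Ziegler bromination, in which hydrogen abstraction should occur at the C6 methyl because that radical is delocalized over C6=C5–C4=C3 onto the C2 carbonyl whereas the C5-methyl radical is only cross-conjugated, and C3 and C5 are substituted so no ring position is open to bromination.

Step 6
Reactants: 11 (6-bromohexyl)benzene; 12 lithium acetylide ethylenediamine complex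
Product: 13 8-phenyloct-1-yne
Conditions: 12 (1.5 equiv), DMSO, 10 °C → rt
Reagents that add atoms: none
Why: SN2 alkylation of an acetylide by an unhindered primary alkyl bromide in a dipolar aprotic solvent.

Step 7
Reactants: 13 8-phenyloct-1-yne; 10 6-(bromomethyl)-3,4-dimethoxy-5-methyl-2H-pyran-2-one
Product: 15 lehualide E [3,4-dimethoxy-5-methyl-6-[(2E)-3-methyl-9-phenylnon-2-en-1-yl]-2H-pyran-2-one], via alkenylalane 14 (not isolated)
Conditions: 13 (1.3 equiv), AlMe3 (2.6 equiv), Cp2ZrCl2 (0.25 equiv), CH2Cl2, 0 °C → rt; volatiles and excess AlMe3 removed in vacuo; then 10 (1.0 equiv), Pd(PPh3)4 (5 mol %), THF, 0 °C → rt; aq. NH4Cl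
Reagents that add atoms: trimethylaluminium, C[Al](C)C
Why: Cp2ZrCl2-catalysed syn-methylalumination of the terminal alkyne places CH3 on the internal carbon and AlMe2 on the terminal carbon, cis to each other (alkenylalane 14); zerovalent palladium then inserts into the C–Br bond of 10 to give an η3 pyranylmethyl (allyl-type, CH2–C6–C5) palladium bromide, the alkenyl group moves from aluminium to palladium, and reductive elimination at the CH2 terminus forms the CH2–CH= bond. The closest known reaction type is the one-pot Negishi carboalumination/cross-coupling of alkenylalanes with allylic and benzylic halides under Pd(PPh3)4 or nickel–phosphine catalysis, as used to attach prenyl-type chains to halomethyl arenes and quinones. No ring is closed and no stereocentre is formed; the E geometry of the trisubstituted alkene follows from syn addition across the alkyne and from retention of alkene configuration in transmetalation and reductive elimination. The step needs regioselective methylalumination (the unbranched terminal alkyne places the metal on the CH terminus), alkenyl rather than methyl transfer to palladium (alkenyl groups transfer faster, and excess AlMe3 is stripped before 10 is added), and bond formation at CH2 rather than at ring carbon C5 of the η3 complex (only attack at CH2 keeps the conjugated 2-pyranone). The lactone carbonyl, a doubly vinylogous ester of low electrophilicity, should outlast the alane at 0 °C because the catalysed coupling is fast.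

**Compound list**

1 | methyl 2-methoxyacetate | COCC(=O)OC | starting material
2 | propanoyl chloride | CCC(=O)Cl | starting material
3 | lithium enolate of methyl 2-methoxyacetate (lithium 1,2-dimethoxyethenolate, enolate geometry not defined) | COC=C(OC)O[Li] | intermediate
4 | methyl 2-methoxy-3-oxopentanoate (racemic) | CCC(=O)C(OC)C(=O)OC | intermediate
5 | N-methoxy-N-methylacetamide | CC(=O)N(C)OC | starting material
6 | dilithium dianion (bis-enolate) of methyl 2-methoxy-3-oxopentanoate (enolate geometries not defined) | CC=C(O[Li])C(OC)=C(OC)O[Li] | intermediate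
7 | methyl 2-methoxy-4-methyl-3,5-dioxohexanoate (mixture of diastereomers and enol tautomers) | CC(=O)C(C)C(=O)C(OC)C(=O)OC | intermediate
8 | 4-hydroxy-3-methoxy-5,6-dimethyl-2H-pyran-2-one | COc1c(O)c(C)c(C)oc1=O | intermediate
9 | 3,4-dimethoxy-5,6-dimethyl-2H-pyran-2-one | COc1c(C)c(C)oc(=O)c1OC | intermediate
10 | 6-(bromomethyl)-3,4-dimethoxy-5-methyl-2H-pyran-2-one | COc1c(C)c(CBr)oc(=O)c1OC | intermediate
11 | (6-bromohexyl)benzene | BrCCCCCCc1ccccc1 | starting material
12 | lithium acetylide ethylenediamine complex | [Li]C#C.NCCN | starting material
13 | 8-phenyloct-1-yne | C#CCCCCCCc1ccccc1 | intermediate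
14 | dimethyl[(1E)-2-methyl-8-phenyloct-1-en-1-yl]alane (Al cis to the vinylic methyl) | C[Al](C)/C=C(\C)CCCCCCc1ccccc1 | intermediate
15 | lehualide E, 3,4-dimethoxy-5-methyl-6-[(2E)-3-methyl-9-phenylnon-2-en-1-yl]-2H-pyran-2-one | COc1c(C)c(C/C=C(\C)CCCCCCc2ccccc2)oc(=O)c1OC | target

**Summary**

Total step count: 7. Longest linear sequence: 6 (steps 1, 2, 3, 4, 5, 7).

**Steps most likely to fail**

Step 7. The alane may transfer methyl instead of alkenyl, may attack the lactone carbonyl or add in conjugate fashion to the pyranone, or the Lewis-acidic medium may degrade the bromide before oxidative addition. The fallback sets out from 13 and separates metalation from coupling. The same methylalumination (AlMe3, Cp2ZrCl2, CH2Cl2, via 14) is quenched with I2 in THF at −30 °C to give (E)-(8-iodo-7-methyloct-7-en-1-yl)benzene F1. Iodine–lithium exchange (t-BuLi, 2 equiv, Et2O, −78 °C) gives [(1E)-2-methyl-8-phenyloct-1-en-1-yl]lithium F2, which is trapped with Bu3SnCl to give tributyl[(1E)-2-methyl-8-phenyloct-1-en-1-yl]stannane F3. A neutral Stille coupling of F3 with 10 (Pd2(dba)3, AsPh3, THF, 50 °C) forms the same CH2–CH= bond with retention of alkene geometry and comes back to the route at 15.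

Step 5. Hydrogen abstraction may compete at the C5 methyl, or bromination may run on to the dibromomethyl stage. The fallback sets out from 4 and carries the C6 substituent at the alcohol oxidation level from the start. Dianion 6 is acylated with 2-[(tert-butyldimethylsilyl)oxy]-N-methoxy-N-methylacetamide to give methyl 6-[(tert-butyldimethylsilyl)oxy]-2-methoxy-4-methyl-3,5-dioxohexanoate F4. DBU in PhMe closes this to 6-{[(tert-butyldimethylsilyl)oxy]methyl}-4-hydroxy-3-methoxy-5-methyl-2H-pyran-2-one F5. Me2SO4/K2CO3 gives 6-{[(tert-butyldimethylsilyl)oxy]methyl}-3,4-dimethoxy-5-methyl-2H-pyran-2-one F6. HF·pyridine in THF frees 6-(hydroxymethyl)-3,4-dimethoxy-5-methyl-2H-pyran-2-one F7. An Appel reaction (CBr4, PPh3, CH2Cl2, 0 °C) comes back to the route at 10 with unambiguous regiochemistry.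

Step 2. The enolizable Weinreb amide may be deprotonated by the dianion instead of acylating it, so that conversion stalls. The fallback sets out from 4 and replaces acylation by aldol addition and oxidation. Dianion 6 is added to acetaldehyde (THF, −78 °C) to give methyl 5-hydroxy-2-methoxy-4-methyl-3-oxohexanoate F8 as a diastereomer mixture. Oxidation of the secondary alcohol with Dess–Martin periodinane (CH2Cl2, rt) comes back to the route at 7.

**Further compounds**

F1 | step 7 | (E)-(8-iodo-7-methyloct-7-en-1-yl)benzene | I/C=C(\C)CCCCCCc1ccccc1
F2 | step 7 | [(1E)-2-methyl-8-phenyloct-1-en-1-yl]lithium | [Li]/C=C(\C)CCCCCCc1ccccc1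
F3 | step 7 | tributyl[(1E)-2-methyl-8-phenyloct-1-en-1-yl]stannane | CCCC[Sn](CCCC)(CCCC)/C=C(\C)CCCCCCc1ccccc1
F4 | step 5 | methyl 6-[(tert-butyldimethylsilyl)oxy]-2-methoxy-4-methyl-3,5-dioxohexanoate | COC(=O)C(OC)C(=O)C(C)C(=O)CO[Si](C)(C)C(C)(C)C
F5 | step 5 | 6-{[(tert-butyldimethylsilyl)oxy]methyl}-4-hydroxy-3-methoxy-5-methyl-2H-pyran-2-one | COc1c(O)c(C)c(CO[Si](C)(C)C(C)(C)C)oc1=O
F6 | step 5 | 6-{[(tert-butyldimethylsilyl)oxy]methyl}-3,4-dimethoxy-5-methyl-2H-pyran-2-one | COc1c(C)c(CO[Si](C)(C)C(C)(C)C)oc(=O)c1OC
F7 | step 5 | 6-(hydroxymethyl)-3,4-dimethoxy-5-methyl-2H-pyran-2-one | COc1c(C)c(CO)oc(=O)c1OC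
F8 | step 2 | methyl 5-hydroxy-2-methoxy-4-methyl-3-oxohexanoate (mixture of diastereomers) | CC(O)C(C)C(=O)C(OC)C(=O)OC
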